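Assumption: the target SMILES has no stereocentre, so the compound is achiral and needs no enantiocontrol. The stereocentre in 4, 5 and 6 is racemic and disappears in step 3.

**Retrosynthetic overview**
1. The C6–aryl bond is made last, by Suzuki coupling of a 6-bromobenzofuran with (4-hydroxyphenyl)boronic acid, without protecting groups.
2. The key disconnection is the aryl C7a–O1 bond of the furan. It is formed by acid-triggered isomerisation of a 5-aryl-5-methyltetronic acid: the benzylic lactone C–O bond ionises and the enol oxygen closes on the free ortho C–H.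
3. The tetronic acid comes from intramolecular Claisen closure of an α-acetoxy-α-arylpropanoate.
4. That ester comes from mono-lithiated 1,4-dibromo-2,5-dimethoxybenzene, methyl pyruvate and Ac2O. The arene pattern already maps onto C3a, C4-OMe, C6 and C7-OMe.
5. Ring order: the butenolide is formed first, its atoms are then transposed into the furan ring of the benzofuran, and the biaryl bond is made last.

**Route**

Step 1
Reactants: 1 1,4-dibromo-2,5-dimethoxybenzene; 2 methyl pyruvate
Product: 5 racemic methyl 2-acetoxy-2-(4-bromo-2,5-dimethoxyphenyl)propanoate, via aryllithium 3 (not isolated), via lithium alkoxide 4 (not isolated)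
Conditions: n-BuLi (1.0 equiv), THF, −78 °C; cannulate into 2 (1.5 equiv), THF, −78 °C; Ac2O (2.5 equiv), −78 °C → rt
Reagents that add atoms: acetic anhydride CC(=O)OC(C)=O
Why: Bromine–lithium exchange on the symmetrical dibromide stops at the OMe-chelated mono-aryllithium, which adds 1,2 to the more electrophilic ketone carbonyl of the α-keto ester (organolithium addition), and the tertiary alkoxide is O-acylated in situ; the new quaternary centre is racemic and is erased in step 3.

Step 2
Reactants: 5 racemic methyl 2-acetoxy-2-(4-bromo-2,5-dimethoxyphenyl)propanoate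
Product: 6 racemic 5-(4-bromo-2,5-dimethoxyphenyl)-4-hydroxy-5-methylfuran-2(5H)-one
Conditions: LiHMDS (2.5 equiv), THF, −78 → 0 °C; 1 M HCl; NaHCO3/HCl extraction
Reagents that add atoms: none
Why: This is the intramolecular Claisen (Dieckmann-type) condensation of an α-acetoxy ester, the standard tetronic acid synthesis, in which the acetate enolate attacks the neighbouring methyl ester and irreversible deprotonation of the vinylogous acid (pKa about 4) drives the closure and allows purification by acid–base extraction.

Step 3
Reactants: 6 racemic 5-(4-bromo-2,5-dimethoxyphenyl)-4-hydroxy-5-methylfuran-2(5H)-one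
Product: 8 methyl 2-(6-bromo-4,7-dimethoxy-3-methyl-1-benzofuran-2-yl)acetate, via benzofuranacetic acid 7 (not isolated)
Conditions: TfOH (20 mol %), HFIP (0.05 M), 40 °C; then MeOH (equal volume), 50 °C
Reagents that add atoms: methanol CO
Why: Proposed new method: TfOH/HFIP protonates the lactone and ionises the tertiary, o-methoxy-stabilised benzylic C5–O bond to an α-acyl (enol-oxenium) benzylic cation, whose C4 oxygen closes on the only free ortho carbon in a 4π oxa-Nazarov-type electrocyclisation that forms the aryl C7a–O1 bond; loss of that ortho proton and protonation of the exocyclic C=C then aromatise to acid 7, so the lactone C–O bond serves as internal oxidant and the step is a pure isomerisation driven by aromatisation; closure at the OMe-bearing ortho carbon is reversible because no proton can be lost there, and the ring-derived Z-enol geometry holds CO2H "inside" and disfavours the competing carbocyclic Nazarov closure; Fischer esterification in the same pot gives 8; the closest known reaction types are the Ag(I)- or acid-induced cyclisation of α-acyl benzylic cations (from α-halo-α-aryl ketones) to benzofurans, the Nazarov cyclisation and TfOH/HFIP ionisation of deactivated benzylic alcohols, none of which has been shown on tetronic acids.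

Step 4
Reactants: 8 methyl 2-(6-bromo-4,7-dimethoxy-3-methyl-1-benzofuran-2-yl)acetate; 9 (4-hydroxyphenyl)boronic acid
Product: 10 phenylcandilide B, methyl 2-[6-(4-hydroxyphenyl)-4,7-dimethoxy-3-methyl-1-benzofuran-2-yl]acetate
Conditions: Pd(OAc)2 (2 mol %), SPhos (4 mol %), K3PO4 (2.5 equiv), 9 (1.3 equiv), degassed THF/H2O 10:1, 60 °C
Reagents that add atoms: none
Why: In this Suzuki–Miyaura coupling SPhos handles the single, electron-rich, mono-ortho-substituted C–Br bond at mild temperature, the free phenol of 9 is tolerated, and phosphate in a mostly organic medium spares the methyl ester.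

**Compound list**
1 | 1,4-dibromo-2,5-dimethoxybenzene | COc1cc(Br)c(OC)cc1Br | starting material
2 | methyl pyruvate | COC(=O)C(C)=O | starting material
3 | (4-bromo-2,5-dimethoxyphenyl)lithium | [Li]c1cc(OC)c(Br)cc1OC | intermediate
4 | lithium alkoxide of methyl 2-(4-bromo-2,5-dimethoxyphenyl)-2-hydroxypropanoate (racemic) | [Li+].COC(=O)C(C)([O-])c1cc(OC)c(Br)cc1OC | intermediate
5 | methyl 2-acetoxy-2-(4-bromo-2,5-dimethoxyphenyl)propanoate (racemic) | COC(=O)C(C)(OC(C)=O)c1cc(OC)c(Br)cc1OC | intermediate
6 | 5-(4-bromo-2,5-dimethoxyphenyl)-4-hydroxy-5-methylfuran-2(5H)-one (racemic) | CC1(OC(=O)C=C1O)c1cc(OC)c(Br)cc1OC | intermediate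
7 | 2-(6-bromo-4,7-dimethoxy-3-methyl-1-benzofuran-2-yl)acetic acid | OC(=O)Cc1oc2c(OC)c(Br)cc(OC)c2c1C | intermediate
8 | methyl 2-(6-bromo-4,7-dimethoxy-3-methyl-1-benzofuran-2-yl)acetate | COC(=O)Cc1oc2c(OC)c(Br)cc(OC)c2c1C | intermediate
9 | (4-hydroxyphenyl)boronic acid | OB(O)c1ccc(O)cc1 | starting material
10 | phenylcandilide B (achiral) | COC(=O)Cc1oc2c(OC)c(-c3ccc(O)cc3)cc(OC)c2c1C | target

Total step count: 4. Longest linear sequence: 4 (1 → 5 → 6 → 8 → 10).

**Steps most likely to fail**

**Step 3 (the proposed new step).**
- Risks: ionisation may be too slow or may end in retro-Friedel–Crafts loss of the arene. The ring-opened β-keto acid may decarboxylate. The cation may alkylate a second molecule, or it may close through carbon to a 2-indanone.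
- Fallback: it uses known reactions only, sets out from 5 and comes back at 8. Ionic hydrogenation (Et3SiH, TFA, cat. TfOH, CH2Cl2) removes the benzylic acetate to give methyl 2-(4-bromo-2,5-dimethoxyphenyl)propanoate F4. LiOH in THF/H2O gives 2-(4-bromo-2,5-dimethoxyphenyl)propanoic acid F5. Carboxylate-directed Pd(II)-catalysed ortho C–H iodination (Pd(OAc)2, PhI(OAc)2/I2, DMF, 60 °C) functionalises the only free ortho position to give 2-(4-bromo-2-iodo-3,6-dimethoxyphenyl)propanoic acid F6. Masamune–Brooks homologation (CDI, then MgCl2, potassium methyl malonate, Et3N) gives methyl 4-(4-bromo-2-iodo-3,6-dimethoxyphenyl)-3-oxopentanoate F7. CuI/DMEDA/Cs2CO3 intramolecular enolate O-arylation then takes place at C–I, with C–Br untouched, and tautomerisation to the aromatic furan gives 8.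

**Step 1.**
- Risks: the aryllithium may enolise or doubly attack methyl pyruvate, and the hindered alkoxide may acetylate incompletely.
- Fallback: it sets out from 1 and comes back at 6, bypassing 5. The carbinol is built by adding a weakly basic acetylide to an aryl ketone instead. Mono-lithiated 1 is acylated with N-methoxy-N-methylacetamide to give 1-(4-bromo-2,5-dimethoxyphenyl)ethan-1-one F1. Lithiated methyl propiolate (LDA, THF, −78 °C) adds to give methyl 4-(4-bromo-2,5-dimethoxyphenyl)-4-hydroxypent-2-ynoate F2. NaOMe/MeOH (conjugate addition, then lactonisation) gives 5-(4-bromo-2,5-dimethoxyphenyl)-4-methoxy-5-methylfuran-2(5H)-one F3. Aqueous NaOH followed by HCl cleaves the vinylogous ester to give 6.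

**Step 4.**
- Risks: the activated methyl ester may be partly saponified under the basic coupling conditions, and 9 may protodeboronate.
- Fallback: it sets out from 7 and comes back at 10, with the order of coupling and esterification reversed. Step 3 is stopped before MeOH is added and 7 is isolated. As its carboxylate, 7 is coupled with 9 (Pd(dppf)Cl2, K2CO3, dioxane/H2O, 80 °C) to give 2-[6-(4-hydroxyphenyl)-4,7-dimethoxy-3-methyl-1-benzofuran-2-yl]acetic acid F8. Fischer esterification (MeOH, cat. H2SO4) then gives 10.

**Further compounds**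
F1 | step 1 | 1-(4-bromo-2,5-dimethoxyphenyl)ethan-1-one | CC(=O)c1cc(OC)c(Br)cc1OC
F2 | step 1 | methyl 4-(4-bromo-2,5-dimethoxyphenyl)-4-hydroxypent-2-ynoate (racemic) | COC(=O)C#CC(C)(O)c1cc(OC)c(Br)cc1OC
F3 | step 1 | 5-(4-bromo-2,5-dimethoxyphenyl)-4-methoxy-5-methylfuran-2(5H)-one (racemic) | COC1=CC(=O)OC1(C)c1cc(OC)c(Br)cc1OC
F4 | step 3 | methyl 2-(4-bromo-2,5-dimethoxyphenyl)propanoate (racemic) | COC(=O)C(C)c1cc(OC)c(Br)cc1OC
F5 | step 3 | 2-(4-bromo-2,5-dimethoxyphenyl)propanoic acid (racemic) | OC(=O)C(C)c1cc(OC)c(Br)cc1OC
F6 | step 3 | 2-(4-bromo-2-iodo-3,6-dimethoxyphenyl)propanoic acid (racemic) | OC(=O)C(C)c1c(I)c(OC)c(Br)cc1OC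
F7 | step 3 | methyl 4-(4-bromo-2-iodo-3,6-dimethoxyphenyl)-3-oxopentanoate (racemic) | COC(=O)CC(=O)C(C)c1c(I)c(OC)c(Br)cc1OC
F8 | step 4 | 2-[6-(4-hydroxyphenyl)-4,7-dimethoxy-3-methyl-1-benzofuran-2-yl]acetic acid | OC(=O)Cc1oc2c(OC)c(-c3ccc(O)cc3)cc(OC)c2c1C
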